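**Retrosynthetic overview**

- The target is a 5,5'-biaryl. One half is a tetrahydrofuran lignan with aryl, CH2OH and benzyl all cis; the other is an aryltetralin. Both halves carry the same C8/C8' stereodiad, so both are cut back to one γ-lactol (Wittig, Sharpless epoxidation, vinyl opening, ozonolysis).
- Key disconnection: the bond from the pendant phenol ring (its carbon para to OH) to the tetralin methine C7, together with C7–C6' of the tetralin ring. Both bonds are made in one flask from the biaryl phenol that already carries the tetrahydrofuran half and the acetylated lactol.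
- Enabling feature: tetralin C7 is a doubly benzylic methine. It lies para to the free OH of a pendant ring whose two ortho positions are blocked (OMe, biaryl bond) and para to the OMe of the fused ring. It also sits 1,3 to the C8' hydroxymethyl group, so it can be stored at the aldehyde level as the anomeric carbon of an oxolane.
- The tetrahydrofuran half comes from the same lactol through its lactone. Aryllithium addition and hemiketal reduction set the 7,8-cis aryl group. Acetylation of its two phenols then switches off its own benzylic ether for the key step.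
- Ring order: oxirane (step 5), oxolane (step 7, kept in the tetrahydrofuran half), biaryl bond (step 14), tetralin carbocycle (step 21).

Key step: step 21

Remark: lignan locants are used (C7 benzylic, C8, C9; primed locants for the benzyl-bearing C6C3 unit). Lactols, the anomeric acetate and the hemiketal are handled as anomeric mixtures because that centre is planarised later. The drawn tetrahydrofuran half is read as (7R,8R,8'S), with aryl, CH2OH and benzyl on one face, and the route is built for that arrangement.

Step 1
Reactants: 1 4-(benzyloxy)-3-methoxybenzyl alcohol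
Product: 2 4-(benzyloxy)-3-methoxybenzyl bromide
Conditions: PBr3 (0.4 equiv), Et2O, 0 °C
Reagents that add atoms: phosphorus tribromide, BrP(Br)Br
Why: Bromination of a primary benzylic alcohol with PBr3 (SN2 on the phosphite ester) is routine for this electron-rich system and leaves the aryl ethers untouched.

Step 2
Reactants: 2 4-(benzyloxy)-3-methoxybenzyl bromide; 3 ethyl (triphenylphosphoranylidene)acetate
Product: 5 ethyl 3-[4-(benzyloxy)-3-methoxyphenyl]-2-(triphenylphosphoranylidene)propanoate, via phosphonium bromide 4 (not isolated)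
Conditions: EtOAc, reflux; then 1 M aq NaOH, CH2Cl2, rt
Reagents that add atoms: none
Why: C-Alkylation of a stabilised phosphorus ylide with a reactive benzylic bromide gives salt 4, and mild aqueous base regenerates the α-substituted ylide without touching the ester.

Step 3
Reactants: 5 α-arylmethyl ylide; 6 (benzyloxy)acetaldehyde
Product: 7 ethyl (E)-4-(benzyloxy)-2-[4-(benzyloxy)-3-methoxybenzyl]but-2-enoate
Conditions: toluene, 80 °C
Reagents that add atoms: none
Why: The Wittig olefination with an α-substituted stabilised ylide should favour the (E)-enoate, which places CH2OBn trans to the ester and cis to the arylmethyl group as the later epoxide opening requires.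

Step 4
Reactants: 7 (E)-enoate
Product: 8 (E)-4-(benzyloxy)-2-[4-(benzyloxy)-3-methoxybenzyl]but-2-en-1-ol
Conditions: DIBAL-H (2.5 equiv), CH2Cl2, −78 °C; aq Rochelle salt
Reagents that add atoms: none
Why: DIBAL-H 1,2-reduction of an α,β-unsaturated ester gives the allylic alcohol with the alkene geometry retained.

Step 5
Reactants: 8 (E)-allylic alcohol
Product: 9 [(2R,3R)-2-[4-(benzyloxy)-3-methoxybenzyl]-3-[(benzyloxy)methyl]oxiran-2-yl]methanol
Conditions: Ti(OiPr)4 (10 mol %), D-(−)-DIPT (12 mol %), t-BuOOH, 4 Å MS, CH2Cl2, −20 °C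
Reagents that add atoms: tert-butyl hydroperoxide, CC(C)(C)OO
Why: In the Sharpless asymmetric epoxidation of this trisubstituted (E)-allylic alcohol the D-(−)-tartrate catalyst delivers oxygen to the face that gives the (2R,3R)-oxirane, which fixes the future tertiary carbinol C8' by reagent control.

Step 6
Reactants: 9 epoxy alcohol
Product: 10 (2S,3S)-2-[4-(benzyloxy)-3-methoxybenzyl]-3-[(benzyloxy)methyl]pent-4-ene-1,2-diol
Conditions: CH2=CHMgBr (4 equiv), CuI (20 mol %), THF, −30 → 0 °C; sat. aq NH4Cl
Reagents that add atoms: vinylmagnesium bromide, C=C[Mg]Br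
Why: In this copper-catalysed SN2 opening of a 2,3-epoxy alcohol by a vinyl Grignard reagent, attack occurs anti at the secondary carbon C8 because the other oxirane carbon is fully substituted, so C8 is set by inversion and the C8'–O bond is untouched.

Step 7
Reactants: 10 vinyl diol
Product: 12 dibenzyl lactol (3S,4S)-4-[4-(benzyloxy)-3-methoxybenzyl]-3-[(benzyloxy)methyl]oxolane-2,4-diol, via hydroxy aldehyde 11 (not isolated)
Conditions: O3, CH2Cl2, −78 °C (Sudan III end point); Me2S, −78 °C → rt
Reagents that add atoms: ozone, [O-][O+]=O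
Why: Ozonolysis with reductive work-up cleaves the only alkene (the indicator-controlled end point spares the arenes), and aldehyde 11 closes spontaneously through its primary C9' hydroxyl (5-exo-trig) to the γ-lactol with C8 and C8' untouched.

Step 8
Reactants: 12 dibenzyl lactol
Product: 13 (3S,4S)-4-(4-hydroxy-3-methoxybenzyl)-3-(hydroxymethyl)oxolane-2,4-diol
Conditions: H2 (1 atm), 10 % Pd/C, EtOAc–EtOH, rt
Reagents that add atoms: none
Why: Catalytic hydrogenolysis removes both benzyl ethers under neutral conditions that neither reduce nor epimerise the lactol.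

Step 9
Reactants: 13 free lactol
Product: 14 lactol triacetate (3S,4S)-2-acetoxy-4-(4-acetoxy-3-methoxybenzyl)-3-(acetoxymethyl)oxolan-4-ol
Conditions: Ac2O, pyridine, 0 °C → rt
Reagents that add atoms: acetic anhydride, CC(=O)OC(C)=O
Why: Standard acetylation esterifies the anomeric, primary and phenolic hydroxyls while the hindered tertiary C8' hydroxyl stays free, which turns the lactol into a glycosyl-acetate-type donor.

Step 10
Reactants: 12 dibenzyl lactol
Product: 15 (3S,4S)-4-[4-(benzyloxy)-3-methoxybenzyl]-3-[(benzyloxy)methyl]-4-hydroxyoxolan-2-one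
Conditions: TEMPO (10 mol %), PhI(OAc)2, CH2Cl2, rt
Reagents that add atoms: none
Why: The oxoammonium (TEMPO) oxidation converts the lactol selectively into the γ-lactone, the tertiary alcohol being inert.

Step 11
Reactants: 15 hydroxy lactone
Product: 16 (3S,4S)-4-[4-(benzyloxy)-3-methoxybenzyl]-3-[(benzyloxy)methyl]-4-(triethylsilyloxy)oxolan-2-one
Conditions: TESOTf, 2,6-lutidine, CH2Cl2, 0 °C
Reagents that add atoms: triethylsilyl triflate, CC[Si](CC)(CC)OS(=O)(=O)C(F)(F)F
Why: Silylation with the triflate and a hindered base protects the tertiary alcohol without enolising the lactone, so that no acidic proton meets the aryllithium.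

Step 12
Reactants: 17 4-bromo-2-methoxyphenol
Product: 18 4-bromo-2-iodo-6-methoxyphenol
Conditions: NIS, TsOH (cat.), MeCN, rt
Reagents that add atoms: N-iodosuccinimide, O=C1CCC(=O)N1I
Why: Electrophilic aromatic iodination is directed by the free OH to its only open ortho position because the para position carries bromine.

Step 13
Reactants: 18 4-bromo-2-iodo-6-methoxyphenol
Product: 19 2-(benzyloxy)-5-bromo-1-iodo-3-methoxybenzene
Conditions: BnBr, K2CO3, DMF, rt
Reagents that add atoms: benzyl bromide, BrCc1ccccc1
Why: The Williamson etherification of the phenoxide gives a protecting group that tolerates palladium coupling and butyllithium.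

Step 14
Reactants: 19 benzyl ether; 20 (2-hydroxy-3-methoxyphenyl)boronic acid
Product: 21 2'-(benzyloxy)-5'-bromo-3,3'-dimethoxy-[1,1'-biphenyl]-2-ol
Conditions: Pd(dppf)Cl2 (5 mol %), K2CO3, dioxane–H2O, 60 °C
Reagents that add atoms: none
Why: The Suzuki–Miyaura coupling is chemoselective for C–I over C–Br in the oxidative addition, which builds the biaryl bond and keeps the bromide para to OBn for the lithiation.

Step 15
Reactants: 21 biaryl phenol
Product: 22 [2'-(benzyloxy)-5'-bromo-3,3'-dimethoxy-[1,1'-biphenyl]-2-yl]oxy(tert-butyl)dimethylsilane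
Conditions: TBSCl, imidazole, DMF, rt
Reagents that add atoms: tert-butyldimethylsilyl chloride, CC(C)(C)[Si](C)(C)Cl
Why: Silylation masks the remaining phenol with a group that survives butyllithium, BF3/silane and hydrogenolysis and is orthogonal to benzyl and acetyl.

Step 16
Reactants: 22 silylated bromobiaryl; 16 silylated lactone
Product: 24 hemiketal (3S,4S)-2-aryl-4-[4-(benzyloxy)-3-methoxybenzyl]-3-[(benzyloxy)methyl]-4-(triethylsilyloxy)oxolan-2-ol, via aryllithium 23 (not isolated)
Conditions: n-BuLi (1.05 equiv), THF, −78 °C; then 16, −78 °C; sat. aq NH4Cl at −78 °C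
Reagents that add atoms: none
Why: Bromine–lithium exchange followed by 1,2-addition of the aryllithium to the γ-lactone stops at the lithium hemiketalate at −78 °C (the tactic used for C-aryl furanosides), so a single aryl group is introduced at C7.

Step 17
Reactants: 24 hemiketal
Product: 26 (2R,3R,4S)-2-aryl-4-[4-(benzyloxy)-3-methoxybenzyl]-3-[(benzyloxy)methyl]-4-(triethylsilyloxy)oxolane (aryl = 4-benzyloxy-3-methoxy-5-[2-(TBSO)-3-methoxyphenyl]phenyl), via oxocarbenium ion 25 (not isolated)
Conditions: Et3SiH (5 equiv), BF3·OEt2 (2 equiv), CH2Cl2, −78 °C; Et3N quench at −78 °C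
Reagents that add atoms: none
Why: In this ionic reductive deoxygenation of a cyclic hemiketal, BF3 generates the aryl-stabilised oxocarbenium ion 25 and Et3SiH attacks C7 from the face anti to the C8 CH2OBn group and syn to the C8' silyloxy group (inside attack on the envelope), which places the aryl group cis to CH2OBn and benzyl (7R), while the low temperature prevents re-ionisation and epimerisation.

Step 18
Reactants: 26 protected tetrahydrofuran half
Product: 27 (2R,3R,4S)-triol with both phenols of the tetrahydrofuran half and the C9 hydroxyl free (TES and TBS retained)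
Conditions: H2 (1 atm), 10 % Pd/C, EtOAc, rt
Reagents that add atoms: none
Why: Hydrogenolysis cleaves the three benzyl ethers, whereas the silyl ethers and the cyclic benzylic ether should persist in a non-protic solvent.

Step 19
Reactants: 27 triol
Product: 28 (2R,3R,4S)-triacetate (TES and TBS retained)
Conditions: Ac2O, pyridine, DMAP (cat.), CH2Cl2, 0 °C → rt
Reagents that add atoms: acetic anhydride, CC(=O)OC(C)=O
Why: DMAP-catalysed acetylation converts both phenols and the primary alcohol into acetates, which lowers the donor power of the oxygen para to C7 and so switches off ionisation of the cis-oxolane.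

Step 20
Reactants: 28 silylated triacetate
Product: 29 biaryl phenol (2R,3R,4S)-triacetate with free biaryl OH and free tertiary OH
Conditions: TBAF–AcOH (1:1, 3 equiv), THF, 0 °C → rt
Reagents that add atoms: none
Why: Fluoride desilylation buffered with acetic acid frees the biaryl phenol and the tertiary alcohol without building up a phenoxide that could cleave or take over the neighbouring acetate.

Step 21
Reactants: 29 biaryl phenol; 14 lactol triacetate
Product: 33 pentaacetate of the target, via oxocarbenium ion 30 (not isolated), via C-aryl tetrahydrofuran 31 (not isolated), via benzylic cation 32 (not isolated)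
Conditions: Sc(OTf)3 (20 mol %), Drierite, CH2Cl2, −30 °C → rt; 14 (1.3 equiv) added slowly
Reagents that add atoms: none
Why: Sc(OTf)3 ionises the anomeric acetate of 14 to oxocarbenium ion 30, which after reversible O-arylation is captured at the carbon para to the only free phenol of 29 to give C-aryl tetrahydrofuran 31; being a p-hydroxybenzyl ether, 31 re-ionises at C7–O9' to cation 32 (a protonated p-quinone methide), and C6' of the tethered ring (para to its OMe) attacks C7, closing the tetralin and freeing the C9' hydroxyl. The closest known reaction types are the Lewis-acid Friedel–Crafts C-arylation of phenols with lactols or furanosyl acetates and the acid isomerisation of 2-aryl-4-benzyltetrahydrofuran lignans into aryltetralins, here run in one flask. One ring is closed, the six-membered carbocycle, by a 6-exo-trig Friedel–Crafts attack on the exocyclic cation, while the oxolane ring of 14 is opened. The only new stereocentre, C7, is set in this closure from the planar cation under control of C8 and C8': in the chair-like transition state the pendant aryl group, C8–CH2OAc and C8'–CH2OH are all equatorial, which should give the 7,8-trans (1S,2S,3S) tetralin whatever the configuration of 31. The step needs site selectivity among four arene rings and survival of the cis-tetrahydrofuran half: only the reacting ring has a free OH, blocked ortho positions and an unhindered para C–H, whereas the other phenols are acetylated, so that their rings are poorer and more hindered nucleophiles and the benzylic C7–O bond of the tetrahydrofuran half, now para to OAc instead of OH, should not ionise under the mild catalyst. Slow addition of 14 keeps the donor concentration low and suppresses its self-condensation and elimination.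

Step 22
Reactants: 33 pentaacetate
Product: 34 target CNP0344108.1
Conditions: NH3 (7 M in MeOH), 0 °C → rt, argon; evaporation
Reagents that add atoms: none
Why: Ammonolysis of the five acetates in methanolic ammonia is mild and needs no aqueous or acidic work-up, so neither the acid-labile p-hydroxybenzyl ether of the cis-oxolane nor any stereocentre is disturbed.

**Compound list**

1 | 4-(benzyloxy)-3-methoxybenzyl alcohol | COc1cc(CO)ccc1OCc1ccccc1 | starting material
2 | 4-(benzyloxy)-3-methoxybenzyl bromide | COc1cc(CBr)ccc1OCc1ccccc1 | intermediate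
3 | ethyl (triphenylphosphoranylidene)acetate | CCOC(=O)C=P(c1ccccc1)(c1ccccc1)c1ccccc1 | starting material
4 | [3-(4-benzyloxy-3-methoxyphenyl)-1-ethoxy-1-oxopropan-2-yl]triphenylphosphonium bromide | CCOC(=O)C(Cc1ccc(OCc2ccccc2)c(OC)c1)[P+](c1ccccc1)(c1ccccc1)c1ccccc1.[Br-] | intermediate
5 | ethyl 3-[4-(benzyloxy)-3-methoxyphenyl]-2-(triphenylphosphoranylidene)propanoate | CCOC(=O)C(Cc1ccc(OCc2ccccc2)c(OC)c1)=P(c1ccccc1)(c1ccccc1)c1ccccc1 | intermediate
6 | (benzyloxy)acetaldehyde | O=CCOCc1ccccc1 | starting material
7 | ethyl (E)-4-(benzyloxy)-2-[4-(benzyloxy)-3-methoxybenzyl]but-2-enoate | CCOC(=O)/C(Cc1ccc(OCc2ccccc2)c(OC)c1)=C/COCc1ccccc1 | intermediate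
8 | (E)-4-(benzyloxy)-2-[4-(benzyloxy)-3-methoxybenzyl]but-2-en-1-ol | OC/C(Cc1ccc(OCc2ccccc2)c(OC)c1)=C/COCc1ccccc1 | intermediate
9 | [(2R,3R)-2-[4-(benzyloxy)-3-methoxybenzyl]-3-[(benzyloxy)methyl]oxiran-2-yl]methanol | OC[C@@]1(Cc2ccc(OCc3ccccc3)c(OC)c2)O[C@@H]1COCc1ccccc1 | intermediate
10 | (2S,3S)-2-[4-(benzyloxy)-3-methoxybenzyl]-3-[(benzyloxy)methyl]pent-4-ene-1,2-diol | C=C[C@@H](COCc1ccccc1)[C@](O)(CO)Cc1ccc(OCc2ccccc2)c(OC)c1 | intermediate
11 | (2S,3S)-3-[4-(benzyloxy)-3-methoxybenzyl]-2-[(benzyloxy)methyl]-3,4-dihydroxybutanal | O=C[C@@H](COCc1ccccc1)[C@](O)(CO)Cc1ccc(OCc2ccccc2)c(OC)c1 | intermediate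
12 | (3S,4S)-4-[4-(benzyloxy)-3-methoxybenzyl]-3-[(benzyloxy)methyl]oxolane-2,4-diol (anomeric mixture) | COc1cc(C[C@@]2(O)COC(O)[C@H]2COCc2ccccc2)ccc1OCc1ccccc1 | intermediate
13 | (3S,4S)-4-(4-hydroxy-3-methoxybenzyl)-3-(hydroxymethyl)oxolane-2,4-diol (anomeric mixture) | COc1cc(C[C@@]2(O)COC(O)[C@H]2CO)ccc1O | intermediate
14 | (3S,4S)-2-acetoxy-4-(4-acetoxy-3-methoxybenzyl)-3-(acetoxymethyl)oxolan-4-ol (anomeric mixture) | COc1cc(C[C@@]2(O)COC(OC(C)=O)[C@H]2COC(C)=O)ccc1OC(C)=O | intermediate
15 | (3S,4S)-4-[4-(benzyloxy)-3-methoxybenzyl]-3-[(benzyloxy)methyl]-4-hydroxyoxolan-2-one | COc1cc(C[C@@]2(O)COC(=O)[C@H]2COCc2ccccc2)ccc1OCc1ccccc1 | intermediate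
16 | (3S,4S)-4-[4-(benzyloxy)-3-methoxybenzyl]-3-[(benzyloxy)methyl]-4-(triethylsilyloxy)oxolan-2-one | COc1cc(C[C@@]2(O[Si](CC)(CC)CC)COC(=O)[C@H]2COCc2ccccc2)ccc1OCc1ccccc1 | intermediate
17 | 4-bromo-2-methoxyphenol | COc1cc(Br)ccc1O | starting material
18 | 4-bromo-2-iodo-6-methoxyphenol | COc1cc(Br)cc(I)c1O | intermediate
19 | 2-(benzyloxy)-5-bromo-1-iodo-3-methoxybenzene | COc1cc(Br)cc(I)c1OCc1ccccc1 | intermediate
20 | (2-hydroxy-3-methoxyphenyl)boronic acid | COc1cccc(B(O)O)c1O | starting material
21 | 2'-(benzyloxy)-5'-bromo-3,3'-dimethoxy-[1,1'-biphenyl]-2-ol | COc1cccc(-c2cc(Br)cc(OC)c2OCc2ccccc2)c1O | intermediate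
22 | TBS ether of 21 | COc1cccc(-c2cc(Br)cc(OC)c2OCc2ccccc2)c1O[Si](C)(C)C(C)(C)C | intermediate
23 | aryllithium from 22 (Li in place of Br) | COc1cccc(-c2cc([Li])cc(OC)c2OCc2ccccc2)c1O[Si](C)(C)C(C)(C)C | intermediate
24 | (3S,4S)-hemiketal, 2-aryl-oxolan-2-ol (anomeric mixture) | COc1cc(C[C@@]2(O[Si](CC)(CC)CC)COC(O)(c3cc(OC)c(OCc4ccccc4)c(-c4cccc(OC)c4O[Si](C)(C)C(C)(C)C)c3)[C@H]2COCc2ccccc2)ccc1OCc1ccccc1 | intermediate
25 | 2-aryl oxocarbenium ion from 24 | COc1cc(C[C@@]2(O[Si](CC)(CC)CC)C[O+]=C(c3cc(OC)c(OCc4ccccc4)c(-c4cccc(OC)c4O[Si](C)(C)C(C)(C)C)c3)[C@H]2COCc2ccccc2)ccc1OCc1ccccc1 | intermediate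
26 | (2R,3R,4S)-2-aryl-3-[(benzyloxy)methyl]-4-[4-(benzyloxy)-3-methoxybenzyl]-4-(triethylsilyloxy)oxolane, all-cis carbon substituents | COc1cc(C[C@@]2(O[Si](CC)(CC)CC)CO[C@@H](c3cc(OC)c(OCc4ccccc4)c(-c4cccc(OC)c4O[Si](C)(C)C(C)(C)C)c3)[C@H]2COCc2ccccc2)ccc1OCc1ccccc1 | intermediate
27 | (2R,3R,4S)-debenzylated triol (TES, TBS retained) | COc1cc(C[C@@]2(O[Si](CC)(CC)CC)CO[C@@H](c3cc(OC)c(O)c(-c4cccc(OC)c4O[Si](C)(C)C(C)(C)C)c3)[C@H]2CO)ccc1O | intermediate
28 | (2R,3R,4S)-triacetate (TES, TBS retained) | COc1cc(C[C@@]2(O[Si](CC)(CC)CC)CO[C@@H](c3cc(OC)c(OC(C)=O)c(-c4cccc(OC)c4O[Si](C)(C)C(C)(C)C)c3)[C@H]2COC(C)=O)ccc1OC(C)=O | intermediate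
29 | (2R,3R,4S)-triacetate with free biaryl phenol and free tertiary alcohol | COc1cc(C[C@@]2(O)CO[C@@H](c3cc(OC)c(OC(C)=O)c(-c4cccc(OC)c4O)c3)[C@H]2COC(C)=O)ccc1OC(C)=O | intermediate
30 | oxocarbenium ion from 14 | COc1cc(C[C@@]2(O)C[O+]=C[C@H]2COC(C)=O)ccc1OC(C)=O | intermediate
31 | C-aryl tetrahydrofuran (bis-oxolane, new C7 undefined) | COc1cc(C[C@@]2(O)CO[C@@H](c3cc(OC)c(OC(C)=O)c(-c4cc(C5OC[C@](O)(Cc6ccc(OC(C)=O)c(OC)c6)[C@@H]5COC(C)=O)cc(OC)c4O)c3)[C@H]2COC(C)=O)ccc1OC(C)=O | intermediate
32 | p-hydroxybenzylic cation (protonated p-quinone methide) | COc1cc(C[C@@]2(O)CO[C@@H](c3cc(OC)c(OC(C)=O)c(-c4cc([CH+][C@@H](COC(C)=O)[C@](O)(CO)Cc5ccc(OC(C)=O)c(OC)c5)cc(OC)c4O)c3)[C@H]2COC(C)=O)ccc1OC(C)=O | intermediate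
33 | pentaacetate of the target: (2R,3R,4S)-oxolane half, (1S,2S,3S)-tetralin half | COc1cc(C[C@@]2(O)CO[C@@H](c3cc(OC)c(OC(C)=O)c(-c4cc([C@H]5c6cc(OC(C)=O)c(OC)cc6C[C@@](O)(CO)[C@@H]5COC(C)=O)cc(OC)c4O)c3)[C@H]2COC(C)=O)ccc1OC(C)=O | intermediate
34 | CNP0344108.1 | COc1cc(C[C@@]2(O)CO[C@@H](c3cc(OC)c(O)c(-c4cc([C@H]5c6cc(O)c(OC)cc6C[C@@](O)(CO)[C@@H]5CO)cc(OC)c4O)c3)[C@H]2CO)ccc1O | target

**Step count**

- Total step count: 22.
- Longest linear sequence: 16 (steps 1–7, 10, 11, 16–22).

**Steps most likely to fail**

Step 21.
- What may go wrong: elimination of the donor towards a furan; closure of the donor's own tethered ring onto the oxocarbenium ion before the phenol arrives, which would leave the C7 facial selectivity to an intermolecular attack; attack by a wrong arene ring; or migration of the acetyl group between the two biaryl oxygens, which would re-activate the cis-oxolane.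
- Fallback: it sets out from 14 and 29 and comes back at 33, and it separates ring closure from union.
- Donor 14 alone is treated with BF3·OEt2 in CH2Cl2 at −40 °C. Without an external nucleophile its tethered ring closes onto the oxocarbenium ion (intramolecular oxocarbenium Friedel–Crafts cyclisation). This should give the O-bridged tetralin F1, a benzo-fused 6-oxabicyclo[3.2.1]octane that has no aldehyde function left and can be purified.
- F1 and 29 are then joined in a separate SN1 Friedel–Crafts benzylation of the phenol (TfOH cat., CH2Cl2, −20 °C). The strained benzylic C7–O bond para to the ring OMe ionises. The C9 acetate shields the face cis to it by participation, and the para carbon of the phenol enters trans to it to give 33.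

Step 17.
- What may go wrong: poor facial selectivity of the hydride delivery, or Lewis-acid re-ionisation of the product with epimerisation of the cis aryl group to the more stable trans arrangement.
- Fallback: it sets out from 24 and comes back at 26, and it avoids any benzylic cation.
- The open hydroxy-ketone tautomer of 24 is reduced under reagent control. A Corey–Bakshi–Shibata reduction (Me-CBS enantiomer chosen for the required C7 configuration, BH3·SMe2, THF, −20 °C, aryl as the large group) gives the (7R)-1,4-diol F2.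
- The primary C9' hydroxyl is sulfonylated selectively (TsCl, pyridine, 0 °C) to the primary tosylate F3.
- NaH in THF closes the oxolane by a 5-exo-tet Williamson displacement at C9', which does not touch C7, so its configuration is retained in 26.

Step 16.
- What may go wrong: enolisation of the lactone by the aryllithium with β-elimination of the silyloxy group, or ring opening of the adduct followed by silyl migration to the primary alkoxide.
- Fallback: it sets out from 16 (with 23 made from 22 as before) and comes back at 24, and it moves the addition to the aldehyde oxidation level.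
- DIBAL-H (CH2Cl2, −78 °C) reduces 16 to the silylated lactol F4.
- After deprotonation with t-BuMgCl, its far more electrophilic aldehyde tautomer takes up aryllithium 23 to give the benzylic alcohol F5 as a C7 epimer mixture.
- Selective oxidation of this electron-rich benzylic alcohol with MnO2 (CH2Cl2, rt) gives the hydroxy ketone, which closes to hemiketal 24.

**Further compounds**

F1 | step 21 | O-bridged tetralin diacetate (benzo-fused 6-oxabicyclo[3.2.1]octane, C7–O–C9' bridge) | COc1cc2C[C@@]3(O)CO[C@@H](c2cc1OC(C)=O)[C@H]3COC(C)=O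
F2 | step 17 | (7R)-1,4-diol from reduction of the open form of 24 | COc1cc(C[C@](CO)(O[Si](CC)(CC)CC)[C@H](COCc2ccccc2)[C@@H](O)c2cc(OC)c(OCc3ccccc3)c(-c3cccc(OC)c3O[Si](C)(C)C(C)(C)C)c2)ccc1OCc1ccccc1
F3 | step 17 | primary C9' tosylate of F2 | COc1cc(C[C@](COS(=O)(=O)c2ccc(C)cc2)(O[Si](CC)(CC)CC)[C@H](COCc2ccccc2)[C@@H](O)c2cc(OC)c(OCc3ccccc3)c(-c3cccc(OC)c3O[Si](C)(C)C(C)(C)C)c2)ccc1OCc1ccccc1
F4 | step 16 | (3S,4S)-4-[4-(benzyloxy)-3-methoxybenzyl]-3-[(benzyloxy)methyl]-4-(triethylsilyloxy)oxolan-2-ol | COc1cc(C[C@@]2(O[Si](CC)(CC)CC)COC(O)[C@H]2COCc2ccccc2)ccc1OCc1ccccc1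
F5 | step 16 | benzylic alcohol, C7 epimer mixture | COc1cc(C[C@](CO)(O[Si](CC)(CC)CC)[C@H](COCc2ccccc2)C(O)c2cc(OC)c(OCc3ccccc3)c(-c3cccc(OC)c3O[Si](C)(C)C(C)(C)C)c2)ccc1OCc1ccccc1
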